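The 2-monosubstituted furan ring (O1, C2 carrying the chain, C3, C4, C5) is treated as the doubly dehydrated form of an open 1,2-dihydroxy-4-oxo chain end, so everything rests on disconnecting the furan O1–C2 bond. In one operation mild acid lets the primary hydroxyl add to the ketone carbon, closing the only ring, and two losses of water aromatise it, so the acid-sensitive furan appears only at the very end. The precursor is racemic 1,2,25-trihydroxypentacosa-9,11-diyn-4-one, assembled from a C15 alkynol and a C7 alkynoic Weinreb amide by Cadiot–Chodkiewicz coupling, methyl ketone formation and a boron aldol with a silyloxyacetaldehyde.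

Key step: step 10

Remark: the target has no stereocentre and no stereogenic double bond, so the single-enantiomer requirement is met trivially; the carbinol centre made in step 8 is carried as the racemate and is erased in step 10.

Step 1
Reactants: 1 prop-2-yn-1-ol (propargyl alcohol); 2 1-bromododecane
Product: 4 pentadec-2-yn-1-ol, via dilithiated propargyl alcohol 3 (not isolated)
Conditions: LiNH2 (2.3 equiv), liq. NH3, −33 °C; then 2 in THF, −33 °C; NH4Cl
Reagents that add atoms: none
Why: Alkylation of the propargyl alcohol dianion (acetylide SN2 reaction), in which the carbanion is far more nucleophilic than the alkoxide, so the unhindered primary bromide should be taken up at carbon only.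

Step 2
Reactants: 4 pentadec-2-yn-1-ol
Product: 6 pentadec-14-yn-1-ol, via dipotassium acetylide alkoxide 5 (not isolated)
Conditions: Li, H2N(CH2)3NH2, 70 °C; KOt-Bu, rt; then 4, rt; H2O
Reagents that add atoms: none
Why: Alkyne zipper reaction, in which potassium 3-aminopropylamide shifts the triple bond along the unbranched chain by repeated propargyl–allenyl proton transfers until it is held irreversibly as the terminal acetylide 5, which the water quench protonates.

Step 3
Reactants: 6 pentadec-14-yn-1-ol
Product: 7 tert-butyldimethyl(pentadec-14-yn-1-yloxy)silane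
Conditions: TBSCl, imidazole, DMF, rt
Reagents that add atoms: tert-butyldimethylsilyl chloride, CC(C)(C)[Si](C)(C)Cl
Why: Imidazole-promoted silylation of an unhindered primary alcohol, which masks the hydroxyl against the Grignard and boron reagents of steps 7 and 8 and is removed together with the second silyl group in step 9.

Step 4
Reactants: 8 hept-6-ynoic acid
Product: 10 N-methoxy-N-methylhept-6-ynamide, via acyl imidazole 9 (not isolated)
Conditions: CDI, CH2Cl2, rt; then MeNHOMe·HCl, rt
Reagents that add atoms: N,O-dimethylhydroxylamine hydrochloride, CNOC.Cl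
Why: Weinreb amide formation through CDI activation, in which acyl imidazole 9 is aminolysed without touching the terminal alkyne; the amide is a ketone precursor that stays inert in the copper/amine coupling of step 6.

Step 5
Reactants: 10 N-methoxy-N-methylhept-6-ynamide
Product: 11 7-bromo-N-methoxy-N-methylhept-6-ynamide
Conditions: NBS, AgNO3 (10 mol%), acetone, rt
Reagents that add atoms: N-bromosuccinimide, O=C1CCC(=O)N1Br
Why: Silver-catalysed electrophilic bromination of a terminal alkyne with NBS, which replaces only the acetylenic hydrogen and tolerates the amide.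

Step 6
Reactants: 7 tert-butyldimethyl(pentadec-14-yn-1-yloxy)silane; 11 7-bromo-N-methoxy-N-methylhept-6-ynamide
Product: 12 22-[(tert-butyldimethylsilyl)oxy]-N-methoxy-N-methyldocosa-6,8-diynamide
Conditions: CuCl (10 mol%), NH2OH·HCl (30 mol%), 30% aq. n-BuNH2, Et2O, 0 °C → rt; slow addition of 11
Reagents that add atoms: none
Why: Cadiot–Chodkiewicz coupling, in which copper(I) joins the terminal alkyne to the 1-bromoalkyne to give the unsymmetrical 1,3-diyne, the ether/aqueous amine two-phase medium keeping the lipophilic silyl ether in solution while hydroxylamine, which would turn a ketone into its oxime, meets only an amide.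

Step 7
Reactants: 12 22-[(tert-butyldimethylsilyl)oxy]-N-methoxy-N-methyldocosa-6,8-diynamide
Product: 14 23-[(tert-butyldimethylsilyl)oxy]tricosa-7,9-diyn-2-one, via magnesium hemiaminal chelate 13 (not isolated)
Conditions: MeMgBr, THF, 0 °C; sat. aq. NH4Cl
Reagents that add atoms: methylmagnesium bromide, C[Mg]Br
Why: Weinreb ketone synthesis, in which the chelated tetrahedral adduct 13 persists until the quench so that exactly one methyl group is delivered, while the Grignard reagent leaves the diyne and the silyl ether alone.

Step 8
Reactants: 14 23-[(tert-butyldimethylsilyl)oxy]tricosa-7,9-diyn-2-one; 15 (tert-butyldimethylsilyloxy)acetaldehyde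
Product: 18 rac-1,25-bis[(tert-butyldimethylsilyl)oxy]-2-hydroxypentacosa-9,11-diyn-4-one, via dibutylboron enolate 16 (not isolated), via dibutylboron aldolate 17 (not isolated)
Conditions: n-Bu2BOTf, i-Pr2NEt, CH2Cl2, −78 °C; then 15, −78 → 0 °C; pH 7 buffer, MeOH, 30% H2O2, 0 °C
Reagents that add atoms: none
Why: Boron-mediated aldol addition, in which dibutylboron triflate and a hindered amine enolise the methyl ketone under kinetic control on the methyl side, enolate 16 adds to the aldehyde through a closed six-membered transition state, and the new carbinol centre at C2 forms as the racemate because neither partner is chiral, which suffices since step 10 destroys it.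

Step 9
Reactants: 18 rac-1,25-bis[(tert-butyldimethylsilyl)oxy]-2-hydroxypentacosa-9,11-diyn-4-one
Product: 19 rac-1,2,25-trihydroxypentacosa-9,11-diyn-4-one
Conditions: HF·pyridine, pyridine, THF, 0 °C → rt; aq. NaHCO3
Reagents that add atoms: none
Why: Fluoride-mediated cleavage of both primary silyl ethers in a pyridine-buffered, slightly acidic medium, chosen over basic fluoride so that the β-hydroxy ketone should not suffer retro-aldol cleavage; any closure to the hemiketal 20 at this stage is harmless because both forms enter step 10.

Step 10
Reactants: 19 rac-1,2,25-trihydroxypentacosa-9,11-diyn-4-one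
Product: 22 target furan 21-(furan-2-yl)henicosa-14,16-diyn-1-ol, via cyclic hemiketal 20 (not isolated), via dihydrofuranol 21 (not isolated)
Conditions: PPTS (20 mol%), 4 Å MS, toluene, 70 °C; Et3N; chromatography on Et3N-washed silica
Reagents that add atoms: none
Why: The C1 primary hydroxyl adds to the protonated C4 carbonyl to give hemiketal 20 (new bond O–C4, the later furan O1–C2), loss of the hemiketal hydroxyl through an oxocarbenium ion with proton loss from C3 gives enol ether 21, and ionisation of its allylic hydroxyl at C2 with proton loss from C1 completes the aromatic ring. The closest known reaction type is the Paal–Knorr-type acid-catalysed cyclodehydration of 3,4-dihydroxy ketones, including aldol adducts of α-silyloxy aldehydes, to furans. The single ring closes in a 5-exo-trig mode. No stereocentre remains in the product: the carbinol centre of 19 and the transient hemiketal centre both become sp2 carbons, so their configuration is irrelevant. The step needs closure through the primary hydroxyl and survival of the furan: the secondary hydroxyl could only form a strained four-membered ring, the remote C25 hydroxyl can add only reversibly, the diyne is inert to a pyridinium acid, and a weak anhydrous acid with sieves removes water without opening or oligomerising the 2-alkylfuran. β-Elimination to the γ-hydroxy enone is no loss, since that enone closes to the same furan under the same conditions.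

Compound list
1 | prop-2-yn-1-ol (propargyl alcohol) | OCC#C | starting material
2 | 1-bromododecane | CCCCCCCCCCCCBr | starting material
3 | dilithium salt of prop-2-yn-1-ol, alkoxide and acetylide (not isolated) | [Li+].[Li+].[O-]CC#[C-] | intermediate
4 | pentadec-2-yn-1-ol | OCC#CCCCCCCCCCCCC | intermediate
5 | acetylide alkoxide of pentadec-14-yn-1-ol, shown as the dipotassium salt (not isolated) | [K+].[K+].[O-]CCCCCCCCCCCCCC#[C-] | intermediate
6 | pentadec-14-yn-1-ol | OCCCCCCCCCCCCCC#C | intermediate
7 | tert-butyldimethyl(pentadec-14-yn-1-yloxy)silane | C#CCCCCCCCCCCCCCO[Si](C)(C)C(C)(C)C | intermediate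
8 | hept-6-ynoic acid | OC(=O)CCCCC#C | starting material
9 | 1-(1H-imidazol-1-yl)hept-6-yn-1-one (not isolated) | C#CCCCCC(=O)n1ccnc1 | intermediate
10 | N-methoxy-N-methylhept-6-ynamide | CON(C)C(=O)CCCCC#C | intermediate
11 | 7-bromo-N-methoxy-N-methylhept-6-ynamide | CON(C)C(=O)CCCCC#CBr | intermediate
12 | 22-[(tert-butyldimethylsilyl)oxy]-N-methoxy-N-methyldocosa-6,8-diynamide | CON(C)C(=O)CCCCC#CC#CCCCCCCCCCCCCCO[Si](C)(C)C(C)(C)C | intermediate
13 | bromomagnesium alkoxide of the tetrahedral methyl adduct of 12, racemic (not isolated) | CON(C)C(C)(O[Mg]Br)CCCCC#CC#CCCCCCCCCCCCCCO[Si](C)(C)C(C)(C)C | intermediate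
14 | 23-[(tert-butyldimethylsilyl)oxy]tricosa-7,9-diyn-2-one | CC(=O)CCCCC#CC#CCCCCCCCCCCCCCO[Si](C)(C)C(C)(C)C | intermediate
15 | (tert-butyldimethylsilyloxy)acetaldehyde | O=CCO[Si](C)(C)C(C)(C)C | starting material
16 | dibutylboron enolate of 14 on the methyl side (not isolated) | C=C(OB(CCCC)CCCC)CCCCC#CC#CCCCCCCCCCCCCCO[Si](C)(C)C(C)(C)C | intermediate
17 | O2-dibutylboryl derivative of aldol 18, racemic (not isolated) | CC(C)(C)[Si](C)(C)OCC(OB(CCCC)CCCC)CC(=O)CCCCC#CC#CCCCCCCCCCCCCCO[Si](C)(C)C(C)(C)C | intermediate
18 | rac-1,25-bis[(tert-butyldimethylsilyl)oxy]-2-hydroxypentacosa-9,11-diyn-4-one | CC(C)(C)[Si](C)(C)OCC(O)CC(=O)CCCCC#CC#CCCCCCCCCCCCCCO[Si](C)(C)C(C)(C)C | intermediate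
19 | rac-1,2,25-trihydroxypentacosa-9,11-diyn-4-one | OCC(O)CC(=O)CCCCC#CC#CCCCCCCCCCCCCCO | intermediate
20 | 2-(21-hydroxyhenicosa-5,7-diyn-1-yl)oxolane-2,4-diol, racemic mixture of diastereomers (not isolated) | OC1(CCCCC#CC#CCCCCCCCCCCCCCO)CC(O)CO1 | intermediate
21 | rac-5-(21-hydroxyhenicosa-5,7-diyn-1-yl)-2,3-dihydrofuran-3-ol (not isolated) | OC1COC(CCCCC#CC#CCCCCCCCCCCCCCO)=C1 | intermediate
22 | 21-(furan-2-yl)henicosa-14,16-diyn-1-ol | OCCCCCCCCCCCCCC#CC#CCCCCc1ccco1 | target

Total step count: 10. Longest linear sequence: 8 steps (1, 2, 3, 6, 7, 8, 9, 10); the amide branch (steps 4 and 5) joins at step 6.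

Steps most likely to fail

1. Step 10. The double dehydration may stall after ring closure, with the hemiketal or the dihydrofuranol accumulating. If it is forced with stronger acid or longer heating, the electron-rich furan may ring-open or oligomerise. The fallback closes the same O–C bond from an alkyne under essentially neutral metal catalysis. It sets out from 12. DIBAL-H (THF, −78 °C) should reduce the Weinreb amide to the aldehyde 22-[(tert-butyldimethylsilyl)oxy]docosa-6,8-diynal F1. Ohira–Bestmann homologation (dimethyl (1-diazo-2-oxopropyl)phosphonate, K2CO3, MeOH, rt) should give the terminal alkyne tert-butyldimethyl(tricosa-14,16,22-triyn-1-yloxy)silane F2. Lithiation (n-BuLi, THF, −78 °C) and addition to 15 should give the propargylic alcohol rac-1,25-bis[(tert-butyldimethylsilyl)oxy]pentacosa-3,9,11-triyn-2-ol F3. HF·pyridine as in step 9 should give rac-pentacosa-3,9,11-triyne-1,2,25-triol F4. Silver nitrate on silica, or Ph3PAuCl/AgOTf (1–2 mol%), in CH2Cl2 at rt should then trigger 5-endo-dig attack of the primary hydroxyl on the activated C4 alkyne carbon and loss of one water (the known silver- or gold-catalysed cyclodehydration of 3-alkyne-1,2-diols). The fallback comes back to the route at 22.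

2. Step 8. Enolisation may occur partly on the methylene side, and the adduct may undergo retro-aldol cleavage or β-elimination during the oxidative work-up. The fallback builds the 1,2-diol by dihydroxylation instead of aldol addition. It sets out from 12. Allylmagnesium bromide (THF, −78 °C, cold buffered quench to avoid conjugation) should give the β,γ-unsaturated ketone 25-[(tert-butyldimethylsilyl)oxy]pentacos-1-ene-9,11-diyn-4-one F5. Upjohn dihydroxylation (cat. OsO4, NMO, acetone–water, 0 °C), which attacks the terminal alkene much faster than the diyne, should give rac-25-[(tert-butyldimethylsilyl)oxy]-1,2-dihydroxypentacosa-9,11-diyn-4-one F6. HF·pyridine as in step 9 removes the remaining silyl group, and the fallback comes back to the route at 19.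

3. Step 6. Halogen–copper exchange may lead to homocoupling of either partner, and conversion may be slow in the two-phase medium. The fallback is an oxidative heterocoupling that needs no bromoalkyne. It sets out from 7 and 10. Glaser–Hay coupling (CuCl/TMEDA, O2, acetone, rt) with a fivefold excess of the inexpensive amide 10 should consume 7 mainly in the cross-coupling. The symmetrical by-products differ strongly in polarity from the product and should be removable by chromatography. The fallback comes back to the route at 12 and makes no compound outside the compound list (F0).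

Further compounds
F1 | step 10 | 22-[(tert-butyldimethylsilyl)oxy]docosa-6,8-diynal | O=CCCCCC#CC#CCCCCCCCCCCCCCO[Si](C)(C)C(C)(C)C
F2 | step 10 | tert-butyldimethyl(tricosa-14,16,22-triyn-1-yloxy)silane | C#CCCCCC#CC#CCCCCCCCCCCCCCO[Si](C)(C)C(C)(C)C
F3 | step 10 | rac-1,25-bis[(tert-butyldimethylsilyl)oxy]pentacosa-3,9,11-triyn-2-ol | CC(C)(C)[Si](C)(C)OCC(O)C#CCCCCC#CC#CCCCCCCCCCCCCCO[Si](C)(C)C(C)(C)C
F4 | step 10 | rac-pentacosa-3,9,11-triyne-1,2,25-triol | OCC(O)C#CCCCCC#CC#CCCCCCCCCCCCCCO
F5 | step 8 | 25-[(tert-butyldimethylsilyl)oxy]pentacos-1-ene-9,11-diyn-4-one | C=CCC(=O)CCCCC#CC#CCCCCCCCCCCCCCO[Si](C)(C)C(C)(C)C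
F6 | step 8 | rac-25-[(tert-butyldimethylsilyl)oxy]-1,2-dihydroxypentacosa-9,11-diyn-4-one | OCC(O)CC(=O)CCCCC#CC#CCCCCCCCCCCCCCO[Si](C)(C)C(C)(C)C
F0 | step 6 | none | none
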